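# Total synthesis proposal for CNP0361406.6 (compound 30)

## Analysis of the target

Target 30 is an ester-linked pseudo-dimer of two p-menthane units. The eastern C15 unit is a cyclohexane (ring A: C5a, C6, C7, C8, C9, C9a). It is cis-fused to a seven-membered unsaturated lactone (ring B: C1(=O), O2, C3H2, C4(CO2H)=C5H, C5a, C9a). The western C14 unit is a cyclohexene (ring C: C1'–C6', C2'=C3') whose C1' carries an (E)-2-(hydroxymethyl)acrylate that acylates the CH2O arm (C10) on C9.

Ring A holds four contiguous stereocentres, C6 (S), C5a (R), C9a (S) and C9 (R). With the isopropyl group equatorial, C5 on C5a is equatorial and trans to it, C1 on C9a is axial and cis to C5, the tertiary OH on C9 is equatorial and cis to C1, and C10 is axial. Ring C holds two stereocentres, C6' (S, same spatial sense as C6) and C1' (R). There the side chain and the isopropyl group are cis, so the two halves are not two states of one monomer.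

Several groups are sensitive:
- C9a–H, whose epimer (trans-fused, all equatorial) should be the more stable one.
- The activated allylic C3–O2 ester bond.
- The doubly allylic C1'–H.
- One free acid beside three hydroxyl groups.

The feature that invites the key move is this: C1 and C5 sit on the adjacent ring A atoms C9a and C5a, on one face, anti to the isopropyl group on C6. They lie next to C9, which has the substitution of a former ketone. This is what remains when the outer C–C bond of a cyclobutane fused to a cyclohexanone is cut, and so it is the retron of an enone [2+2] photoadduct.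

The hard points are four: the contra-thermodynamic C9a, the cis pair C1'/C6', two trisubstituted enoates with CH2O cis to the ring, and a union that tolerates neither strong base nor strong nucleophile.

## Retrosynthetic reasoning

**30 to 17 and 28.** 30 is traced to its tert-butyl ester 29, and 29 is cut at the O–C10 bond into spiro-epoxide 17 and diol acid 28. The cut is placed here because the epoxide is protecting group and activating group of the C9 diol at the same time. Attack at the CH2 terminus touches no stereocentre, and the tertiary OH appears only at the end. The forward reaction needs a carboxylate to open a 1,1-disubstituted epoxide in the presence of free primary alcohols, so the eastern acid is masked.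

**17 to 11 and 15.** Ring B of 17 is cut at two bonds, O2–C3 and C4=C5. This releases acid aldehyde 11 and phosphonoacrylate 15, which holds C3, C4 and the carboxyl carbon. All remaining complexity then sits in a monocyclic ring A carrying C1 at the acid level and C5 at the aldehyde level, cis to each other.

**11 to 8.** In 11, C1 and C5 are joined again. This leads to the cyclobutene silyl enol ether 9 and to cyclobutanone 8. The bond is drawn here because a four-membered ring locks C9a and C5a cis, makes epimerisation at C9a impossible while C9 is a ketone, and tells C1 from C5 by oxidation level when it is cleaved.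

**8 to 6.** The ketone of 8 is masked as the exocyclic methylene of 7, and the spiro-epoxide of 7 comes from the ring A ketone of 6 by methylene transfer. The order matters. The C9 carbonyl has to be used up before the cyclobutanone is unveiled, otherwise a 1,3-diketone would open by retro-Claisen cleavage at the wrong bond.

**6 to 4 and 5.** 6 is cut at C9a–C1 and C5a–C5 into (S)-cryptone 4 and allene 5. Two C–C bonds and two stereocentres arise in one photochemical operation from a C9 enone with a single stereocentre, and the concave shape of 6 then controls C9.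

**4 to 1 and 2.** 4 is opened at its C=C bond to keto aldehyde 3, and 3 at the bond between the alpha carbon of 1 and the terminal carbon of 2.

**28 to 25 and 15.** 28 is traced to its fully acid-labile derivative 27. 27 is cut at C=C and at the CH2–O bond into aldehyde 25, reagent 15 and an alkoxide, so one C3 reagent serves both halves.

**25 to 20 and 2.** 25 goes back through 24, 23 and 22 to ketone 21, in which the isopropyl group is an acetyl group. 21 is cut at C1'–C6' and C4'–C5' into diene 20 and 2. Every intermolecular C–C bond formation next to an existing isopropyl group would give the trans isomer. The endo rule of a Diels–Alder reaction gives the cis pair directly, and both diene substituents direct to the same regioisomer.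

**20 to 18 and 19.** 20 is cut at its central C–C bond into alkyne 18 and alkene 19.

## Alternatives that were turned down

**Alternative 1:** This is the textbook route. The O–acyl bond at C10 is cut by esterification of a diol, ring B by lactonisation, and ring A is dressed by 1,4-addition of a vinyl copper reagent to 4 with C-acylation of the enolate to give beta-keto ester A1.
- C9a of A1 is the acidic carbon of a 1,3-dicarbonyl unit, so it settles in the equatorial, trans arrangement, whereas 30 needs the axial, cis one.
- The same acidic proton quenches any basic methylene donor at C9.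
- Non-basic methylenation followed by epoxidation would bring oxygen from the wrong face.
- The route is short on paper but has no handle on C9a and C9.

**Alternative 2:** This is the biomimetic single-monomer route. Epoxy lactone acid A2 would be made once. Part of it would be hydrolysed and fragmented with loss of CO2 (carboxylate on C9a pushes, epoxide on C9 leaves) to a western acid, and the two would be joined.
- The fragmentation keeps the configuration of C5a, so it gives the trans acid A3, the C1' epimer of what 30 contains.
- The free acid of A2 would compete in the union.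
- The symmetry that this plan uses is absent in this stereoisomer.

**Alternative 3:** This is an aldol-lactonisation cascade. The C9–C9a and O–C1 bonds are cut, so that open-chain keto acid A4 would close ring A and a beta-lactone in one nucleophile-catalysed step. The strained acyl group would then be passed on to build ring B.
- It closes two rings at once and gives OH and C1 cis by necessity.
- In the ammonium enolate, however, allylic 1,3-strain places C5a–H in the enolate plane, and the chain must reach C9a from the face opposite to the vinyl group.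
- The product should therefore be A5, with C1 trans to C5 and both C9a and C9 inverted.
- A catalyst would have to overrule the substrate in a mismatched pair.

Key step: step 3

Assumption: the (S)-prolinol-derived oxazaborolidinium ion of step 11 is taken to expose the same face of 2 as it does of acrylates, which leads to 21; if the sense is opposite, the enantiomeric catalyst is used.

Assumption: 11 is drawn in its open form, although it should rest as the cyclic hydroxylactone (pseudo-acid).

## Route

Step 1
Reactants: 1 3-methylbutanal; 2 but-3-en-2-one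
Product: 3 (S)-2-isopropyl-5-oxohexanal
Conditions: (S)-2-[methoxy(diphenyl)methyl]pyrrolidine (5 mol %), ethyl 3,4-dihydroxybenzoate (20 mol %), neat, 4 °C
Reagents that add atoms: none
Why: Enamine-catalysed asymmetric Michael addition; the diarylmethyl group shields one face of the E-enamine of 1, so that the new C–C bond sets the isopropyl-bearing centre (future C6) as S.

Step 2
Reactants: 3 (S)-2-isopropyl-5-oxohexanal
Product: 4 (S)-4-isopropylcyclohex-2-en-1-one ((S)-cryptone)
Conditions: LiOH (0.1 equiv), i-PrOH, rt
Reagents that add atoms: none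
Why: Intramolecular aldol condensation of the methyl ketone onto the aldehyde; the stereocentre ends up gamma to the carbonyl group and should survive the mild base.

Step 3
Reactants: 4 (S)-4-isopropylcyclohex-2-en-1-one; 5 allene (propa-1,2-diene)
Product: 6 (1R,5S,6S)-5-isopropyl-8-methylidenebicyclo[4.2.0]octan-2-one (cis-fused, cyclobutane anti to the isopropyl group)
Conditions: hν (medium-pressure Hg lamp, Pyrex, λ > 300 nm), 5 (excess), CH2Cl2, −78 °C; then filtration through basic Al2O3
Reagents that add atoms: none
Why: Excitation and intersystem crossing give the twisted triplet enone, which adds to 5 stepwise through a triplet 1,4-biradical that closes after spin inversion; this is the intermolecular enone–allene [2+2] photocycloaddition, a reaction type with close precedent on 4-substituted cyclohexenones. It forms C9a–C1 and C5a–C5 (target numbering) in one operation, and the four-membered ring is closed by recombination of the two radical centres of the biradical. Allene adds head-to-head, its sp carbon ending on the alpha carbon, so the exocyclic methylene marks the future lactone carbonyl C1 and the ring CH2 marks the future vinyl carbon C5. C5a is controlled by the isopropyl group on C6, because the pyramidalised beta carbon of the triplet bonds on the face anti to this pseudo-equatorial group. C9a is controlled by ring strain, because only the cis-fused bicyclo[4.2.0]octanone is stable and any trans-fused isomer should epimerise through its enol on basic Al2O3. The step needs chemoselectivity against enone dimerisation and against secondary photolysis of the beta,gamma-unsaturated ketone, which excess 5, low temperature and the Pyrex cut-off should secure. The strain stored here keeps C9a fixed through steps 4 to 6 and drives the C1–C5 cleavage in step 7.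

Step 4
Reactants: 6 (1R,5S,6S)-5-isopropyl-8-methylidenebicyclo[4.2.0]octan-2-one
Product: 7 5-isopropyl-8-methylidenespiro[bicyclo[4.2.0]octane-2,2'-oxirane] (epoxide O on the cyclobutane face, epoxide CH2 on the isopropyl face)
Conditions: Me3S+ I−, NaH, DMSO/THF, 0 °C
Reagents that add atoms: trimethylsulfonium iodide C[S+](C)C.[I-]
Why: Corey–Chaykovsky epoxidation; the unstabilised ylide adds irreversibly on the convex face, opposite to the cyclobutane, so that C10 ends on the isopropyl face and O on the cyclobutane face (C9 R). C9a cannot epimerise because the trans-fused isomer is too strained.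

Step 5
Reactants: 7 5-isopropyl-8-methylidenespiro[bicyclo[4.2.0]octane-2,2'-oxirane]
Product: 8 5-isopropylspiro[bicyclo[4.2.0]octane-2,2'-oxiran]-8-one (configuration as in 7)
Conditions: O3, CH2Cl2, −78 °C; then Me2S
Reagents that add atoms: ozone [O-][O+]=O
Why: Ozonolysis of the only C=C bond, with the epoxide inert; it is done after step 4 so that no 1,3-diketone open to retro-Claisen cleavage is ever present.

Step 6
Reactants: 8 5-isopropylspiro[bicyclo[4.2.0]octane-2,2'-oxiran]-8-one
Product: 9 5-isopropyl-8-(trimethylsilyloxy)spiro[bicyclo[4.2.0]oct-7-ene-2,2'-oxirane]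
Conditions: LiN(i-Pr)2, Me3SiCl (in situ quench), THF, −78 °C
Reagents that add atoms: chlorotrimethylsilane C[Si](C)(C)Cl
Why: Kinetic enolisation and O-silylation; the base takes a proton from the open CH2 (C5) and not the hindered ring-fusion C9a–H, and the internal quench leaves no time for beta-elimination of the epoxide.

Step 7
Reactants: 9 5-isopropyl-8-(trimethylsilyloxy)spiro[bicyclo[4.2.0]oct-7-ene-2,2'-oxirane]
Product: 11 (3R,4S,5S,6S)-5-formyl-6-isopropyl-1-oxaspiro[2.5]octane-4-carboxylic acid, via silyl ester aldehyde 10 (not isolated)
Conditions: O3, CH2Cl2, −78 °C; Me2S; then THF/H2O, rt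
Reagents that add atoms: ozone [O-][O+]=O
Why: Ozonolysis of a silyl enol ether cuts C1–C5 with release of the ring strain and leaves C1 as acid and C5 as aldehyde, so the two carbons are told apart without a selective step. C9a and C5a are not touched, and the trans-diaxial C1 and C10 cannot reach each other.

Step 8
Reactants: 12 tert-butyl 2-(diethoxyphosphoryl)acetate; 13 formaldehyde (as paraformaldehyde)
Product: 15 tert-butyl 2-(diethoxyphosphoryl)acrylate, via hydroxymethyl phosphonate 14 (not isolated)
Conditions: (CH2O)n, piperidine (0.1 equiv), AcOH (0.1 equiv), toluene, reflux, Dean–Stark trap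
Reagents that add atoms: none
Why: Knoevenagel condensation of a doubly activated methylene compound with formaldehyde; the buffered amine catalyst spares the tert-butyl ester.

Step 9
Reactants: 11 (3R,4S,5S,6S)-5-formyl-6-isopropyl-1-oxaspiro[2.5]octane-4-carboxylic acid; 15 tert-butyl 2-(diethoxyphosphoryl)acrylate
Product: 17 tert-butyl (5aR,6S,9R,9aS)-6-isopropyl-1-oxo-3,5a,6,7,8,9a-hexahydro-1H-spiro[2-benzoxepine-9,2'-oxirane]-4-carboxylate, via acyloxy phosphonate 16 (not isolated)
Conditions: K2CO3 (1.1 equiv), 18-crown-6 (0.2 equiv), THF (high dilution), 0 °C → rt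
Reagents that add atoms: none
Why: Proposed new method: the potassium carboxylate of 11 should add reversibly to the doubly activated alkene of 15 (oxa-Michael) to give the anion of 16, which is drained by an irreversible intramolecular Horner–Wadsworth–Emmons reaction with the neighbouring formyl group; the closest known reaction type is the tandem conjugate addition/olefination of 2-phosphonoacrylates with alkoxides and phenoxides that carry a carbonyl group (2,5-dihydrofurans, 2H-chromenes), and carboxylate donors are untested; the seven-membered ring forces C5a and C3 to be cis on the new C4=C5 bond, and the weak base should leave C9a and C5a alone.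

Step 10
Reactants: 18 tert-butyldimethyl(prop-2-yn-1-yloxy)silane; 19 allyl acetate
Product: 20 (E)-4-{[(tert-butyldimethylsilyl)oxy]methyl}penta-2,4-dien-1-yl acetate
Conditions: second-generation Grubbs catalyst (H2IMes)(PCy3)Cl2Ru=CHPh (5 mol %), 19 (3 equiv), CH2Cl2, 40 °C
Reagents that add atoms: none
Why: Cross enyne metathesis joins a terminal alkyne and a terminal alkene to a 1,3-disubstituted diene with all atoms kept. Secondary metathesis should favour the E isomer, and any Z isomer cannot reach the s-cis form and stays behind in step 11.

Step 11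
Reactants: 20 (E)-4-{[(tert-butyldimethylsilyl)oxy]methyl}penta-2,4-dien-1-yl acetate; 2 but-3-en-2-one
Product: 21 {(1S,6R)-6-acetyl-3-{[(tert-butyldimethylsilyl)oxy]methyl}cyclohex-2-en-1-yl}methyl acetate (cis)
Conditions: (S)-3,3-diphenyl-1-(2-methylphenyl)tetrahydro-1H,3H-pyrrolo[1,2-c][1,3,2]oxazaborole·HN(SO2CF3)2 (20 mol %), CH2Cl2, −78 → −40 °C
Reagents that add atoms: none
Why: Catalytic enantioselective Diels–Alder reaction; the 1- and 3-substituents of 20 both direct the acetyl-bearing carbon to C1 of the diene. The endo transition state places acetyl and CH2OAc cis (C1'/C6'), and the chiral Lewis acid blocks one face of the coordinated enone and sets the absolute sense.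

Step 12
Reactants: 21 {(1S,6R)-6-acetyl-3-{[(tert-butyldimethylsilyl)oxy]methyl}cyclohex-2-en-1-yl}methyl acetate
Product: 22 {(1S,6R)-3-{[(tert-butyldimethylsilyl)oxy]methyl}-6-(prop-1-en-2-yl)cyclohex-2-en-1-yl}methyl acetate
Conditions: Ph3PCH3Br, KN(SiMe3)2, THF, −78 → 0 °C
Reagents that add atoms: methyltriphenylphosphonium bromide C[P+](c1ccccc1)(c1ccccc1)c1ccccc1.[Br-]
Why: Wittig methylenation of a methyl ketone, with the acetate inert to the ylide; any enolisation should take place at the methyl group and not at the hindered C6'–H, so the cis pair is kept.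

Step 13
Reactants: 22 {(1S,6R)-3-{[(tert-butyldimethylsilyl)oxy]methyl}-6-(prop-1-en-2-yl)cyclohex-2-en-1-yl}methyl acetate
Product: 23 {(1R,6S)-3-{[(tert-butyldimethylsilyl)oxy]methyl}-6-isopropylcyclohex-2-en-1-yl}methyl acetate
Conditions: H2 (1 atm), RhCl(PPh3)3 (5 mol %), benzene/EtOH, rt
Reagents that add atoms: none
Why: Homogeneous hydrogenation picks the 1,1-disubstituted isopropenyl group over the trisubstituted ring alkene, as in the limonene and carvone series; no stereocentre is made (the descriptors change by priority only).

Step 14
Reactants: 23 {(1R,6S)-3-{[(tert-butyldimethylsilyl)oxy]methyl}-6-isopropylcyclohex-2-en-1-yl}methyl acetate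
Product: 24 {(1R,6S)-3-{[(tert-butyldimethylsilyl)oxy]methyl}-6-isopropylcyclohex-2-en-1-yl}methanol
Conditions: K2CO3 (0.2 equiv), MeOH, 0 °C
Reagents that add atoms: none
Why: Transesterification of a primary acetate; the silyl ether is stable under these conditions.

Step 15
Reactants: 24 {(1R,6S)-3-{[(tert-butyldimethylsilyl)oxy]methyl}-6-isopropylcyclohex-2-en-1-yl}methanol
Product: 25 (1R,6S)-3-{[(tert-butyldimethylsilyl)oxy]methyl}-6-isopropylcyclohex-2-ene-1-carbaldehyde
Conditions: 1,1,1-triacetoxy-1,1-dihydro-1,2-benziodoxol-3(1H)-one (DMP), CH2Cl2, 0 °C → rt; used at once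
Reagents that add atoms: none
Why: Periodinane oxidation works without base, which should keep the beta,gamma-unsaturated, alpha-chiral aldehyde from epimerisation and from conjugation.

Step 16
Reactants: 25 (1R,6S)-3-{[(tert-butyldimethylsilyl)oxy]methyl}-6-isopropylcyclohex-2-ene-1-carbaldehyde; 15 tert-butyl 2-(diethoxyphosphoryl)acrylate
Product: 27 tert-butyl (E)-2-(tert-butoxymethyl)-3-{(1R,6S)-3-{[(tert-butyldimethylsilyl)oxy]methyl}-6-isopropylcyclohex-2-en-1-yl}acrylate, via tert-butoxy phosphonate 26 (not isolated)
Conditions: 15, KOt-Bu (1.0 equiv), t-BuOH/THF, −78 °C; then 25, −78 → 0 °C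
Reagents that add atoms: potassium tert-butoxide CC(C)(C)[O-].[K+]
Why: Known tandem alkoxide conjugate addition/Horner–Wadsworth–Emmons olefination of a 2-phosphonoacrylate; all alkoxide is used up before 25 is added, so only the soft phosphonate anion meets the aldehyde. The alpha-branched aldehyde and the alpha-substituted phosphonate should favour the E enoate (ring trans to the ester, cis to CH2O).

Step 17
Reactants: 27 tert-butyl (E)-2-(tert-butoxymethyl)-3-{(1R,6S)-3-{[(tert-butyldimethylsilyl)oxy]methyl}-6-isopropylcyclohex-2-en-1-yl}acrylate
Product: 28 (E)-2-(hydroxymethyl)-3-[(1R,6S)-3-(hydroxymethyl)-6-isopropylcyclohex-2-en-1-yl]acrylic acid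
Conditions: CF3CO2H/CH2Cl2/H2O (10:10:1), 0 °C → rt; then aq. NaHCO3/MeOH; acidification to pH 3
Reagents that add atoms: none
Why: One acidolysis removes the tert-butyl ester, the tert-butyl ether and the silyl ether, and the mild basic wash cleaves any trifluoroacetate formed on the primary alcohols; acid does not endanger C1'.

Step 18
Reactants: 17 tert-butyl (5aR,6S,9R,9aS)-6-isopropyl-1-oxo-3,5a,6,7,8,9a-hexahydro-1H-spiro[2-benzoxepine-9,2'-oxirane]-4-carboxylate; 28 (E)-2-(hydroxymethyl)-3-[(1R,6S)-3-(hydroxymethyl)-6-isopropylcyclohex-2-en-1-yl]acrylic acid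
Product: 29 tert-butyl ester of the target (C4 carboxyl masked, all hydroxyl groups free)
Conditions: 28 (1.3 equiv), Cs2CO3 (0.3 equiv), DMF, 55 °C
Reagents that add atoms: none
Why: Nucleophilic opening of a 1,1-disubstituted epoxide by a caesium carboxylate at the CH2 terminus (SN2), which leaves C9–O untouched and unveils the tertiary alcohol. The carboxylate outruns the neutral primary alcohols, and the excess acid protonates the alkoxide, so the medium stays too weakly basic to epimerise C9a.

Step 19
Reactants: 29 tert-butyl ester of the target
Product: 30 target CNP0361406.6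
Conditions: CF3CO2H/CH2Cl2 (1:3), 0 °C; aq. NaHCO3 work-up, then pH 3
Reagents that add atoms: none
Why: Acidolysis of the tert-butyl ester through the tert-butyl cation; lactone, acyclic ester and C9a are stable to acid, and no palladium or base, which would attack the allylic C3–O2 bond or C9a–H, is needed.

## Compound list

1 | 3-methylbutanal | CC(C)CC=O | starting material
2 | but-3-en-2-one | CC(=O)C=C | starting material
3 | (S)-2-isopropyl-5-oxohexanal | CC(C)[C@@H](C=O)CCC(C)=O | intermediate
4 | (S)-4-isopropylcyclohex-2-en-1-one | CC(C)[C@@H]1CCC(=O)C=C1 | intermediate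
5 | allene | C=C=C | starting material
6 | (1R,5S,6S)-5-isopropyl-8-methylidenebicyclo[4.2.0]octan-2-one | CC(C)[C@@H]1CCC(=O)[C@H]2C(=C)C[C@@H]12 | intermediate
7 | 5-isopropyl-8-methylidenespiro[bicyclo[4.2.0]octane-2,2'-oxirane] | CC(C)[C@@H]1CC[C@]3(CO3)[C@H]2C(=C)C[C@@H]12 | intermediate
8 | 5-isopropylspiro[bicyclo[4.2.0]octane-2,2'-oxiran]-8-one | CC(C)[C@@H]1CC[C@]3(CO3)[C@H]2C(=O)C[C@@H]12 | intermediate
9 | 5-isopropyl-8-(trimethylsilyloxy)spiro[bicyclo[4.2.0]oct-7-ene-2,2'-oxirane] | CC(C)[C@@H]1CC[C@]3(CO3)[C@H]2C(O[Si](C)(C)C)=C[C@@H]12 | intermediate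
10 | trimethylsilyl 5-formyl-6-isopropyl-1-oxaspiro[2.5]octane-4-carboxylate | CC(C)[C@@H]1CC[C@]2(CO2)[C@@H](C(=O)O[Si](C)(C)C)[C@H]1C=O | intermediate
11 | (3R,4S,5S,6S)-5-formyl-6-isopropyl-1-oxaspiro[2.5]octane-4-carboxylic acid | CC(C)[C@@H]1CC[C@]2(CO2)[C@@H](C(=O)O)[C@H]1C=O | intermediate
12 | tert-butyl 2-(diethoxyphosphoryl)acetate | CCOP(=O)(CC(=O)OC(C)(C)C)OCC | starting material
13 | formaldehyde (paraformaldehyde) | C=O | starting material
14 | tert-butyl 2-(diethoxyphosphoryl)-3-hydroxypropanoate | CCOP(=O)(OCC)C(CO)C(=O)OC(C)(C)C | intermediate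
15 | tert-butyl 2-(diethoxyphosphoryl)acrylate | CCOP(=O)(OCC)C(=C)C(=O)OC(C)(C)C | intermediate
16 | 3-tert-butoxy-2-(diethoxyphosphoryl)-3-oxopropyl ester of 11 | CC(C)[C@@H]1CC[C@]2(CO2)[C@@H](C(=O)OCC(C(=O)OC(C)(C)C)P(=O)(OCC)OCC)[C@H]1C=O | intermediate
17 | tert-butyl (5aR,6S,9R,9aS)-6-isopropyl-1-oxo-3,5a,6,7,8,9a-hexahydro-1H-spiro[2-benzoxepine-9,2'-oxirane]-4-carboxylate | CC(C)[C@@H]1CC[C@]3(CO3)[C@H]2C(=O)OCC(C(=O)OC(C)(C)C)=C[C@@H]12 | intermediate
18 | tert-butyldimethyl(prop-2-yn-1-yloxy)silane | C#CCO[Si](C)(C)C(C)(C)C | starting material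
19 | allyl acetate | C=CCOC(C)=O | starting material
20 | (E)-4-{[(tert-butyldimethylsilyl)oxy]methyl}penta-2,4-dien-1-yl acetate | C=C(CO[Si](C)(C)C(C)(C)C)/C=C/COC(C)=O | intermediate
21 | {(1S,6R)-6-acetyl-3-{[(tert-butyldimethylsilyl)oxy]methyl}cyclohex-2-en-1-yl}methyl acetate | CC(=O)OC[C@H]1C=C(CO[Si](C)(C)C(C)(C)C)CC[C@H]1C(C)=O | intermediate
22 | {(1S,6R)-3-{[(tert-butyldimethylsilyl)oxy]methyl}-6-(prop-1-en-2-yl)cyclohex-2-en-1-yl}methyl acetate | CC(=O)OC[C@H]1C=C(CO[Si](C)(C)C(C)(C)C)CC[C@H]1C(C)=C | intermediate
23 | {(1R,6S)-3-{[(tert-butyldimethylsilyl)oxy]methyl}-6-isopropylcyclohex-2-en-1-yl}methyl acetate | CC(=O)OC[C@H]1C=C(CO[Si](C)(C)C(C)(C)C)CC[C@H]1C(C)C | intermediate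
24 | {(1R,6S)-3-{[(tert-butyldimethylsilyl)oxy]methyl}-6-isopropylcyclohex-2-en-1-yl}methanol | OC[C@H]1C=C(CO[Si](C)(C)C(C)(C)C)CC[C@H]1C(C)C | intermediate
25 | (1R,6S)-3-{[(tert-butyldimethylsilyl)oxy]methyl}-6-isopropylcyclohex-2-ene-1-carbaldehyde | O=C[C@H]1C=C(CO[Si](C)(C)C(C)(C)C)CC[C@H]1C(C)C | intermediate
26 | tert-butyl 3-tert-butoxy-2-(diethoxyphosphoryl)propanoate | CCOP(=O)(OCC)C(COC(C)(C)C)C(=O)OC(C)(C)C | intermediate
27 | tert-butyl (E)-2-(tert-butoxymethyl)-3-{(1R,6S)-3-{[(tert-butyldimethylsilyl)oxy]methyl}-6-isopropylcyclohex-2-en-1-yl}acrylate | CC(C)(C)OC(=O)/C(=C/[C@H]1C=C(CO[Si](C)(C)C(C)(C)C)CC[C@H]1C(C)C)COC(C)(C)C | intermediate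
28 | (E)-2-(hydroxymethyl)-3-[(1R,6S)-3-(hydroxymethyl)-6-isopropylcyclohex-2-en-1-yl]acrylic acid | OC(=O)/C(=C/[C@H]1C=C(CO)CC[C@H]1C(C)C)CO | intermediate
29 | tert-butyl ester of the target | CC(C)[C@@H]1CC[C@](O)(COC(=O)/C(=C/[C@H]2C=C(CO)CC[C@H]2C(C)C)CO)[C@H]2C(=O)OCC(C(=O)OC(C)(C)C)=C[C@@H]12 | intermediate
30 | CNP0361406.6 | CC(C)[C@@H]1CC[C@](O)(COC(=O)/C(=C/[C@H]2C=C(CO)CC[C@H]2C(C)C)CO)[C@H]2C(=O)OCC(C(=O)O)=C[C@@H]12 | target

## Step count and risk

Total step count: 19.

Longest linear sequence: 10. The eastern branch runs through steps 1–7, 9, 18 and 19. The western branch, steps 10–19, is equally long.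

**Step 9 (Proposed new method).**
- Risk: the carboxylate may add too weakly, so that anionic oligomerisation of 15, enolisation of the formyl group with loss of configuration at C5a, or slow intermolecular opening of the epoxide take over.
- Fallback (known chemistry, from 11 back to 17): Wittig methylenation of 11 with two equivalents of ylide should give vinyl acid F1. O-alkylation of its caesium salt with tert-butyl 2-(bromomethyl)acrylate gives diene ester F2. Ring-closing metathesis with the second-generation Hoveyda–Grubbs catalyst (H2IMes)Cl2Ru(=CH-C6H4-2-O-i-Pr) in warm toluene closes ring B at C4=C5 and returns to 17.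

**Step 3 (key step).**
- Risk: attack on both faces of the triplet, partial head-to-tail orientation, enone dimerisation and further photolysis of the product are the likely losses, since the isopropyl group is the only control element.
- Fallback (photochemistry replaced by a thermal ketene cycloaddition, from 4 back to 8): methylene transfer to 4 (axial attack) gives vinyl epoxide F3. Dichloroketene (Cl3CCOCl, Zn–Cu, Et2O/DME) should add to its ring alkene anti to the isopropyl group, with the carbonyl carbon on C9a, because the C9 oxygen disfavours positive charge at C9a. This gives dichlorocyclobutanone F4. Zn/AcOH removes both chlorines and returns to 8.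

**Step 11.**
- Risk: incomplete face or endo selectivity with a simple methyl ketone, and acid-induced loss of the allylic silyl ether.
- Fallback (catalyst control replaced by auxiliary control, from 20 back to 21): (S)-3-acryloyl-4-benzyloxazolidin-2-one and Et2AlCl in CH2Cl2 at −78 °C should give imide F5 through the chelated s-cis acrylimide, whose benzyl group blocks one face. LiSEt converts it into thioester F6, and Me2CuLi at −78 °C gives 21.

**Step 18.**
- Risk: the CH2 terminus is next to a quaternary carbon, so opening may be slow. Long heating invites acyl exchange at the allylic C3, attack of the free alcohols on the lactone, and epimerisation at C9a.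
- Fallback (union by acylation, from 17 and 28 back to 30): excess caesium formate with formic acid in DMF opens 17 to formate F7, and KHCO3 in MeOH frees diol F8. Separately, 28 is silylated (t-BuMe2SiCl, imidazole) to tris-silyl compound F9, whose silyl ester is hydrolysed to bis-silyl acid F10. 2-Methyl-6-nitrobenzoic anhydride with DMAP joins F10 to the primary alcohol of F8 to give protected dimer F11. Aqueous CF3CO2H removes all three acid-labile groups to give 30.

## Further compounds

F1 | step 9 | 6-isopropyl-5-vinyl-1-oxaspiro[2.5]octane-4-carboxylic acid (configuration as in 11) | CC(C)[C@@H]1CC[C@]2(CO2)[C@@H](C(=O)O)[C@H]1C=C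
F2 | step 9 | 2-(tert-butoxycarbonyl)allyl ester of F1 | CC(C)[C@@H]1CC[C@]2(CO2)[C@@H](C(=O)OCC(=C)C(=O)OC(C)(C)C)[C@H]1C=C
F3 | step 3 | 6-isopropyl-1-oxaspiro[2.5]oct-4-ene (epoxide O trans to isopropyl) | CC(C)[C@@H]1CC[C@]2(CO2)C=C1
F4 | step 3 | 7,7-dichloro-5-isopropylspiro[bicyclo[4.2.0]octane-2,2'-oxiran]-8-one | CC(C)[C@@H]1CC[C@]3(CO3)[C@H]2C(=O)C(Cl)(Cl)[C@@H]12
F5 | step 11 | cis Diels–Alder imide of 20 with (S)-3-acryloyl-4-benzyloxazolidin-2-one | CC(=O)OC[C@H]1C=C(CO[Si](C)(C)C(C)(C)C)CC[C@H]1C(=O)N1[C@@H](Cc2ccccc2)COC1=O
F6 | step 11 | S-ethyl thioester derived from F5 | CC(=O)OC[C@H]1C=C(CO[Si](C)(C)C(C)(C)C)CC[C@H]1C(=O)SCC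
F7 | step 18 | C10 formate of the C9 diol derived from 17 | CC(C)[C@@H]1CC[C@](O)(COC=O)[C@H]2C(=O)OCC(C(=O)OC(C)(C)C)=C[C@@H]12
F8 | step 18 | C9/C10 diol derived from 17 | CC(C)[C@@H]1CC[C@](O)(CO)[C@H]2C(=O)OCC(C(=O)OC(C)(C)C)=C[C@@H]12
F9 | step 18 | tris(tert-butyldimethylsilyl) derivative of 28 | CC(C)(C)[Si](C)(C)OC(=O)/C(=C/[C@H]1C=C(CO[Si](C)(C)C(C)(C)C)CC[C@H]1C(C)C)CO[Si](C)(C)C(C)(C)C
F10 | step 18 | bis(tert-butyldimethylsilyl) ether of 28 (free acid) | OC(=O)/C(=C/[C@H]1C=C(CO[Si](C)(C)C(C)(C)C)CC[C@H]1C(C)C)CO[Si](C)(C)C(C)(C)C
F11 | step 18 | bis-silyl ether tert-butyl ester of the target | CC(C)[C@@H]1CC[C@](O)(COC(=O)/C(=C/[C@H]2C=C(CO[Si](C)(C)C(C)(C)C)CC[C@H]2C(C)C)CO[Si](C)(C)C(C)(C)C)[C@H]2C(=O)OCC(C(=O)OC(C)(C)C)=C[C@@H]12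
A1 | alternative 1 | methyl 3-isopropyl-6-oxo-2-vinylcyclohexane-1-carboxylate (all trans) | CC(C)[C@@H]1CCC(=O)[C@H](C(=O)OC)[C@H]1C=C
A2 | alternative 2 | free acid of 17 | CC(C)[C@@H]1CC[C@]3(CO3)[C@H]2C(=O)OCC(C(=O)O)=C[C@@H]12
A3 | alternative 2 | C1' epimer of 28 (trans) | OC(=O)/C(=C/[C@@H]1C=C(CO)CC[C@H]1C(C)C)CO
A4 | alternative 3 | 8-[(tert-butyldimethylsilyl)oxy]-4-isopropyl-7-oxo-3-vinyloctanoic acid | CC(C)[C@H](CCC(=O)CO[Si](C)(C)C(C)(C)C)[C@H](C=C)CC(=O)O
A5 | alternative 3 | cyclohexane-fused beta-lactone with C1 trans to the vinyl group | CC(C)[C@@H]1CC[C@]2(CO[Si](C)(C)C(C)(C)C)OC(=O)[C@@H]2[C@H]1C=C
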